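**Retrosynthetic overview**
- The last disconnections are the C11–C12 bond (Stille hydroxymethylation of a (Z)-β-iodoenone) and the C3 ester; the trienoic acid comes from carboalumination of an enyne followed by a Heck coupling.
- Ring B (C5–C6–C7–C8–C9–C10) is not assembled directly. It is generated from the five-membered ring (C5–C6–C8–C9–C10) of a cis-hydrindane: an iodonium-triggered semipinacol shift of a 1-propynyl cyclopentanol inserts the alkyne carbon as C7 between C8 and C6.
- The enabling feature is that, in ring B, the C8 carbonyl lies between the oxygen-bearing C9 and the fully substituted exocyclic C7=C11 alkene. A 2-alkylidenecyclohexanone is the product pattern of an alkynyl-carbinol 1,2-shift; anti addition puts CH3 cis to C6 and the heteroatom cis to C8=O, and the C9 silyloxy group makes C6, not C9, the migrating carbon.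
- The hydrindane is built on a chiral ring A enone: cuprate addition and enolate allylation (C4, C5), Wacker/aldol cyclopentenone annulation, 1,4-hydrosilylation (C10) and Rubottom oxidation (C9).
- Order of ring formation: ring A (purchased) → five-membered ring (step 5) → ring B by one-carbon enlargement of that ring (step 10).

Key step: step 10

Remark on locants: eremophilane numbering of the target is used throughout (ring A = C1–C5, C10; ring B = C5–C10; C11–C13 on C7; methyls C14 on C5 and C15 on C4); β is the face of the C5 methyl; hydrindane intermediates keep these locants (five-membered ring = C5, C6, C8, C9, C10).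
Assumption: enantiopure (R)-4-(tert-butyldimethylsilyloxy)cyclohex-2-en-1-one is taken as a purchasable building block.

**Route**

Step 1
Reactants: 1 (R)-4-(tert-butyldimethylsilyloxy)cyclohex-2-en-1-one
Product: 2 (R)-4-(tert-butyldimethylsilyloxy)-2-iodocyclohex-2-en-1-one
Conditions: I2, pyridine, CH2Cl2, 0 °C → rt
Reagents that add atoms: iodine, II
Why: α-Iodination of the enone by pyridine addition–iodination–elimination is routine for 4-silyloxycyclohexenones and should leave the γ-stereocentre untouched.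

Step 2
Reactants: 2 (R)-4-(tert-butyldimethylsilyloxy)-2-iodocyclohex-2-en-1-one
Product: 3 (R)-4-(tert-butyldimethylsilyloxy)-2-methylcyclohex-2-en-1-one
Conditions: SnMe4, PdCl2(PhCN)2 (5 mol %), AsPh3, CuI, NMP, 80 °C
Reagents that add atoms: tetramethylstannane, C[Sn](C)(C)C
Why: Stille methylation of an α-iodoenone under copper co-catalysis should replace iodine by methyl under neutral conditions that do not eliminate the γ-silyloxy group.

Step 3
Reactants: 3 (R)-4-(tert-butyldimethylsilyloxy)-2-methylcyclohex-2-en-1-one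
Product: 5 (2R,3R,4R)-2-allyl-4-(tert-butyldimethylsilyloxy)-2,3-dimethylcyclohexan-1-one, via lithium enolate 4 (not isolated)
Conditions: Me2CuLi (CuI, MeLi), Et2O, −78 → −20 °C; then allyl bromide, HMPA, THF, −78 → 0 °C
Reagents that add atoms: lithium dimethylcuprate, [Li+].C[Cu-]C; allyl bromide, C=CCBr
Why: In this conjugate addition–enolate alkylation the cuprate should add anti to the γ-silyloxy group (sets C4), and the regiodefined tetrasubstituted enolate should be allylated anti to the new vicinal methyl, which is held axial by A(1,2) strain, so that the C5 quaternary centre forms with the two methyls cis.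

Step 4
Reactants: 5 (2R,3R,4R)-2-allyl-4-(tert-butyldimethylsilyloxy)-2,3-dimethylcyclohexan-1-one
Product: 6 (2R,3R,4R)-4-(tert-butyldimethylsilyloxy)-2,3-dimethyl-2-(2-oxopropyl)cyclohexan-1-one
Conditions: PdCl2 (10 mol %), CuCl, O2 (1 atm), DMF/H2O (7:1), rt
Reagents that add atoms: water, O
Why: Wacker–Tsuji oxidation should convert the terminal alkene with Markovnikov selectivity into the methyl ketone, as is standard for α-allyl ketones with a quaternary α-carbon, without touching a stereocentre.

Step 5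
Reactants: 6 (2R,3R,4R)-4-(tert-butyldimethylsilyloxy)-2,3-dimethyl-2-(2-oxopropyl)cyclohexan-1-one
Product: 8 3α-(tert-butyldimethylsilyloxy)-4β,5β-dimethylhydrind-9-en-8-one [(6R,7R,7aR)-6-(tert-butyldimethylsilyloxy)-7,7a-dimethyl-1,4,5,6,7,7a-hexahydro-2H-inden-2-one], via aldol adduct 7 (not isolated)
Conditions: KOH, MeOH, 60 °C
Reagents that add atoms: none
Why: Intramolecular aldol condensation of the 1,4-diketone (cyclopentenone annulation) should close the five-membered ring C5–C6–C8–C9–C10 by attack of the methyl-ketone enolate (C9) on the ring ketone (C10) and dehydration; the bridged alternative aldol cannot dehydrate and reverts.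

Step 6
Reactants: 8 3α-(tert-butyldimethylsilyloxy)-4β,5β-dimethylhydrind-9-en-8-one
Product: 9 3α-(tert-butyldimethylsilyloxy)-8-(triethylsilyloxy)-4β,5β-dimethyl-10βH-hydrind-8-ene (cis-fused)
Conditions: Et3SiH, RhCl(PPh3)3 (2 mol %), toluene, 60 °C
Reagents that add atoms: triethylsilane, CC[SiH](CC)CC
Why: Rhodium-catalysed 1,4-hydrosilylation should give the regiodefined C8=C9 silyl enol ether and deliver hydride to C10 on the face of the angular methyl (the opposite face being screened by the axial hydrogens of ring A, as in hydrogenation and copper hydride reduction of angularly methylated hydrindenones and octalones), which sets the cis ring fusion.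

Step 7
Reactants: 9 3α-(tert-butyldimethylsilyloxy)-8-(triethylsilyloxy)-4β,5β-dimethyl-10βH-hydrind-8-ene
Product: 12 3α-(tert-butyldimethylsilyloxy)-9β-hydroxy-4β,5β-dimethyl-10βH-hydrindan-8-one, via silyloxy epoxide 10 (not isolated), via α-triethylsilyloxy ketone 11 (not isolated)
Conditions: mCPBA, NaHCO3, CH2Cl2, 0 °C; then AcOH/THF/H2O, rt
Reagents that add atoms: 3-chloroperoxybenzoic acid, OOC(=O)c1cccc(Cl)c1
Why: In this Rubottom oxidation the peracid should epoxidise the only alkene on the convex β face of the cis-hydrindane (anti to C1), silyl migration gives the 9β-silyloxy ketone, and mild acid frees the 9β-hydroxyl (cis to H10) while the C3 TBS ether survives.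

Step 8
Reactants: 12 3α-(tert-butyldimethylsilyloxy)-9β-hydroxy-4β,5β-dimethyl-10βH-hydrindan-8-one
Product: 13 3α-(tert-butyldimethylsilyloxy)-9β-(triisopropylsilyloxy)-4β,5β-dimethyl-10βH-hydrindan-8-one
Conditions: TIPSOTf, 2,6-lutidine, CH2Cl2, −78 → 0 °C
Reagents that add atoms: triisopropylsilyl trifluoromethanesulfonate, CC(C)[Si](OS(=O)(=O)C(F)(F)F)(C(C)C)C(C)C
Why: Silylation of the acyloin hydroxyl with the silyl triflate and a hindered base should occur without enolising C9 and gives an ether that outlasts later removal of the TBS group.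

Step 9
Reactants: 13 3α-(tert-butyldimethylsilyloxy)-9β-(triisopropylsilyloxy)-4β,5β-dimethyl-10βH-hydrindan-8-one
Product: 14 3α-(tert-butyldimethylsilyloxy)-8β-hydroxy-8α-(prop-1-ynyl)-9β-(triisopropylsilyloxy)-4β,5β-dimethyl-10βH-hydrindane
Conditions: CH3C≡CMgBr, CeCl3, THF, −78 °C
Reagents that add atoms: prop-1-ynylmagnesium bromide, CC#C[Mg]Br
Why: Organocerium 1,2-addition should add the alkynyl group to the enolisable α-silyloxy ketone without enolisation, anti to the adjacent silyloxy group as drawn; the C8 configuration is inconsequential because C8 becomes the ketone carbon in step 10.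

Step 10
Reactants: 14 3α-(tert-butyldimethylsilyloxy)-8β-hydroxy-8α-(prop-1-ynyl)-9β-(triisopropylsilyloxy)-4β,5β-dimethyl-10βH-hydrindane
Product: 15 3α-(tert-butyldimethylsilyloxy)-11-iodo-9β-(triisopropylsilyloxy)-10βH-12-noreremophil-7(11)Z-en-8-one
Conditions: NIS (1.3 equiv), PhI(OH)OTs (10 mol %), MeCN, 0 °C → rt
Reagents that add atoms: N-iodosuccinimide, O=C1CCC(=O)N1I
Why: Proposed new method: N-iodosuccinimide, activated by the catalytic hypervalent-iodine sulfonate, should transfer iodonium (I+) to the propynyl π bond of 14 to give a bridged iodirenium ion, and the C8–C6 ring bond, antiperiplanar to the breaking C7–I+ bond, then shifts from C8 to C7 while the carbinol oxygen collapses to the C8 ketone (alkynyl-carbinol semipinacol rearrangement). The closest known reaction type is the halonium-induced ring enlargement of 1-(haloethynyl)cyclopentanols to (Z)-β,β-dihaloenones with the same reagent pair, together with gold- or palladium-mediated enlargements of 1-alkynylcyclobutanols; the extension proposed here is to a non-halogenated propynyl group on an unstrained, α-silyloxylated cyclopentanol. Ring B is not closed by a cyclisation but arises by ring enlargement: the former alkyne carbon C7 is inserted between C8 and C6 of the five-membered ring (1,2-alkyl shift, five → six), driven by C=O formation. No new sp3 stereocentre is formed and C9 and C10 are untouched; the only new stereo-element, the tetrasubstituted C7=C11 geometry, is fixed by anti addition of the migrating C6 and iodine across the alkyne, which places iodine cis to the C8 carbonyl and the methyl cis to C6. The step needs migration of C6 and not C9, which the 9-silyloxy group secures because its inductive effect disfavours C9 as the electron-deficient migrating carbon. It also needs the 1,2-shift to win over ionisation at C8 (Meyer–Schuster or Rupe-type transposition, dehydration), which the same β-oxygen and the weakly acidic, non-ionising medium secure; the alkyne is the only π bond present.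

Step 11
Reactants: 15 3α-(tert-butyldimethylsilyloxy)-11-iodo-9β-(triisopropylsilyloxy)-10βH-12-noreremophil-7(11)Z-en-8-one
Product: 16 3α-hydroxy-11-iodo-9β-(triisopropylsilyloxy)-10βH-12-noreremophil-7(11)Z-en-8-one
Conditions: HF·pyridine, THF, 0 °C
Reagents that add atoms: none
Why: In this selective desilylation the ordinary secondary TBS ether should be cleaved by HF·pyridine much faster than the bulkier, carbonyl-deactivated TIPS ether, and the non-nucleophilic medium spares the β-iodoenone.

Fragment 2 (the acid):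

Step 12
Reactants: 17 (E)-oct-2-enal
Product: 18 (E)-non-3-en-1-yne
Conditions: TMSCHN2, n-BuLi, THF, −78 °C → rt
Reagents that add atoms: (trimethylsilyl)diazomethane, C[Si](C)(C)C=[N+]=[N-]
Why: Colvin homologation with lithiated (trimethylsilyl)diazomethane should add 1,2 to the enal and give the terminal alkyne via the alkylidene carbene, with the E alkene retained and without the conjugate-addition problems of methanolic alternatives.

Step 13
Reactants: 18 (E)-non-3-en-1-yne
Product: 20 (1E,3E)-1-iodo-2-methylnona-1,3-diene, via dienylalane 19 (not isolated)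
Conditions: AlMe3, Cp2ZrCl2, CH2Cl2, 0 °C → rt; then I2, THF, −30 → 0 °C
Reagents that add atoms: trimethylaluminium, C[Al](C)C; iodine, II
Why: Zirconium-catalysed carboalumination (Negishi) should add methyl and aluminium syn across the terminal alkyne with methyl on the internal carbon, and iodinolysis with retention gives the 1E iodide, which sets the future 4E trisubstituted alkene.

Step 14
Reactants: 20 (1E,3E)-1-iodo-2-methylnona-1,3-diene; 21 ethyl acrylate
Product: 22 ethyl (2E,4E,6E)-5-methyldodeca-2,4,6-trienoate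
Conditions: Pd(OAc)2 (5 mol %), K2CO3, Bu4NCl, DMF, 40 °C
Reagents that add atoms: none
Why: Heck coupling under ligand-free phase-transfer conditions should proceed with retention at the alkenyl iodide, and syn β-hydride elimination forms the new 2E alkene.

Step 15
Reactants: 22 ethyl (2E,4E,6E)-5-methyldodeca-2,4,6-trienoate
Product: 23 (2E,4E,6E)-5-methyldodeca-2,4,6-trienoic acid
Conditions: LiOH, THF/MeOH/H2O, rt; then 1 M HCl
Reagents that add atoms: lithium hydroxide, [Li+].[OH-]
Why: Saponification of the ethyl ester under mild conditions should free the acid without isomerising the triene.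

Fragment union and endgame:

Step 16
Reactants: 16 3α-hydroxy-11-iodo-9β-(triisopropylsilyloxy)-10βH-12-noreremophil-7(11)Z-en-8-one; 23 (2E,4E,6E)-5-methyldodeca-2,4,6-trienoic acid
Product: 24 11-iodo-3α-[(2E,4E,6E)-5-methyldodeca-2,4,6-trienoyloxy]-9β-(triisopropylsilyloxy)-10βH-12-noreremophil-7(11)Z-en-8-one
Conditions: EDC·HCl, DMAP (0.3 equiv), CH2Cl2, 0 °C → rt
Reagents that add atoms: none
Why: Steglich (carbodiimide) esterification should acylate the only free hydroxyl, the equatorial C3 alcohol, with retention, and substoichiometric DMAP limits addition to the hindered β-iodoenone.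

Step 17
Reactants: 24 11-iodo-3α-[(2E,4E,6E)-5-methyldodeca-2,4,6-trienoyloxy]-9β-(triisopropylsilyloxy)-10βH-12-noreremophil-7(11)Z-en-8-one
Product: 25 9β-hydroxy-11-iodo-3α-[(2E,4E,6E)-5-methyldodeca-2,4,6-trienoyloxy]-10βH-12-noreremophil-7(11)Z-en-8-one
Conditions: TBAF, AcOH (1:1), THF, 0 °C → rt
Reagents that add atoms: none
Why: Acetic acid-buffered fluoride desilylation should remove the α-keto TIPS ether without enolising the acyloin (the 9β-hydroxyl is equatorial in the preferred cis-decalin conformer and so is also the stable epimer), cleaving the ester or adding to the β-iodoenone.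

Step 18
Reactants: 25 9β-hydroxy-11-iodo-3α-[(2E,4E,6E)-5-methyldodeca-2,4,6-trienoyloxy]-10βH-12-noreremophil-7(11)Z-en-8-one
Product: 26 9β,12-dihydroxy-3α-[(2E,4E,6E)-5-methyldodeca-2,4,6-trienoyloxy]-10βH-eremophil-7(11)Z-en-8-one (CNP0226738.1)
Conditions: Bu3SnCH2OH, Pd(PPh3)4 (10 mol %), CuI (20 mol %), DMF, 50 °C
Reagents that add atoms: (tributylstannyl)methanol, CCCC[Sn](CO)(CCCC)CCCC
Why: Stille coupling of the activated β-iodoenone with the hydroxymethylstannane should transfer CH2OH with retention of alkene geometry (CH2OH cis to the C8 carbonyl) under neutral conditions that spare the acyloin, the trienoate and the acid-sensitive γ-hydroxy enone.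

**Compound list**
1 | (R)-4-(tert-butyldimethylsilyloxy)cyclohex-2-en-1-one | O=C1C=C[C@H](O[Si](C)(C)C(C)(C)C)CC1 | starting material
2 | (R)-4-(tert-butyldimethylsilyloxy)-2-iodocyclohex-2-en-1-one | O=C1C(I)=C[C@H](O[Si](C)(C)C(C)(C)C)CC1 | intermediate
3 | (R)-4-(tert-butyldimethylsilyloxy)-2-methylcyclohex-2-en-1-one | O=C1C(C)=C[C@H](O[Si](C)(C)C(C)(C)C)CC1 | intermediate
4 | lithium (3R,4R)-4-(tert-butyldimethylsilyloxy)-2,3-dimethylcyclohex-1-en-1-olate | [Li+].CC(C)(C)[Si](C)(C)O[C@@H]1CCC([O-])=C(C)[C@H]1C | intermediate (not isolated)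
5 | (2R,3R,4R)-2-allyl-4-(tert-butyldimethylsilyloxy)-2,3-dimethylcyclohexan-1-one | CC(C)(C)[Si](C)(C)O[C@@H]1CCC(=O)[C@](C)(CC=C)[C@H]1C | intermediate
6 | (2R,3R,4R)-4-(tert-butyldimethylsilyloxy)-2,3-dimethyl-2-(2-oxopropyl)cyclohexan-1-one | CC(C)(C)[Si](C)(C)O[C@@H]1CCC(=O)[C@](C)(CC(C)=O)[C@H]1C | intermediate
7 | 3α-(tert-butyldimethylsilyloxy)-10β-hydroxy-4β,5β-dimethylhydrindan-8-one (cis-fused aldol adduct) | CC(C)(C)[Si](C)(C)O[C@@H]1CC[C@]2(O)CC(=O)C[C@]2(C)[C@H]1C | intermediate (not isolated)
8 | 3α-(tert-butyldimethylsilyloxy)-4β,5β-dimethylhydrind-9-en-8-one | CC(C)(C)[Si](C)(C)O[C@@H]1CCC2=CC(=O)C[C@]2(C)[C@H]1C | intermediate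
9 | 3α-(tert-butyldimethylsilyloxy)-8-(triethylsilyloxy)-4β,5β-dimethyl-10βH-hydrind-8-ene | CC(C)(C)[Si](C)(C)O[C@@H]1CC[C@@H]2C=C(O[Si](CC)(CC)CC)C[C@]2(C)[C@H]1C | intermediate
10 | 8β,9β-epoxide of 9 (8-triethylsilyloxy oxirane) | CC(C)(C)[Si](C)(C)O[C@@H]1CC[C@@H]2[C@H]3O[C@@]3(O[Si](CC)(CC)CC)C[C@]2(C)[C@H]1C | intermediate (not isolated)
11 | 3α-(tert-butyldimethylsilyloxy)-9β-(triethylsilyloxy)-4β,5β-dimethyl-10βH-hydrindan-8-one | CC(C)(C)[Si](C)(C)O[C@@H]1CC[C@@H]2[C@@H](O[Si](CC)(CC)CC)C(=O)C[C@]2(C)[C@H]1C | intermediate (not isolated)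
12 | 3α-(tert-butyldimethylsilyloxy)-9β-hydroxy-4β,5β-dimethyl-10βH-hydrindan-8-one | CC(C)(C)[Si](C)(C)O[C@@H]1CC[C@@H]2[C@@H](O)C(=O)C[C@]2(C)[C@H]1C | intermediate
13 | 3α-(tert-butyldimethylsilyloxy)-9β-(triisopropylsilyloxy)-4β,5β-dimethyl-10βH-hydrindan-8-one | CC(C)(C)[Si](C)(C)O[C@@H]1CC[C@@H]2[C@@H](O[Si](C(C)C)(C(C)C)C(C)C)C(=O)C[C@]2(C)[C@H]1C | intermediate
14 | 3α-(tert-butyldimethylsilyloxy)-8β-hydroxy-8α-(prop-1-ynyl)-9β-(triisopropylsilyloxy)-4β,5β-dimethyl-10βH-hydrindane | CC(C)(C)[Si](C)(C)O[C@@H]1CC[C@@H]2[C@@H](O[Si](C(C)C)(C(C)C)C(C)C)[C@](O)(C#CC)C[C@]2(C)[C@H]1C | intermediate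
15 | 3α-(tert-butyldimethylsilyloxy)-11-iodo-9β-(triisopropylsilyloxy)-10βH-12-noreremophil-7(11)Z-en-8-one | CC(C)(C)[Si](C)(C)O[C@@H]1CC[C@@H]2[C@@H](O[Si](C(C)C)(C(C)C)C(C)C)C(=O)/C(=C(/C)I)C[C@]2(C)[C@H]1C | intermediate
16 | 3α-hydroxy-11-iodo-9β-(triisopropylsilyloxy)-10βH-12-noreremophil-7(11)Z-en-8-one | O[C@@H]1CC[C@@H]2[C@@H](O[Si](C(C)C)(C(C)C)C(C)C)C(=O)/C(=C(/C)I)C[C@]2(C)[C@H]1C | intermediate
17 | (E)-oct-2-enal | CCCCC/C=C/C=O | starting material
18 | (E)-non-3-en-1-yne | CCCCC/C=C/C#C | intermediate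
19 | dimethyl[(1E,3E)-2-methylnona-1,3-dienyl]alumane | CCCCC/C=C/C(C)=C/[Al](C)C | intermediate (not isolated)
20 | (1E,3E)-1-iodo-2-methylnona-1,3-diene | CCCCC/C=C/C(C)=C/I | intermediate
21 | ethyl acrylate | C=CC(=O)OCC | starting material
22 | ethyl (2E,4E,6E)-5-methyldodeca-2,4,6-trienoate | CCCCC/C=C/C(C)=C/C=C/C(=O)OCC | intermediate
23 | (2E,4E,6E)-5-methyldodeca-2,4,6-trienoic acid | CCCCC/C=C/C(C)=C/C=C/C(=O)O | intermediate
24 | 11-iodo-3α-[(2E,4E,6E)-5-methyldodeca-2,4,6-trienoyloxy]-9β-(triisopropylsilyloxy)-10βH-12-noreremophil-7(11)Z-en-8-one | CCCCC/C=C/C(C)=C/C=C/C(=O)O[C@@H]1CC[C@@H]2[C@@H](O[Si](C(C)C)(C(C)C)C(C)C)C(=O)/C(=C(/C)I)C[C@]2(C)[C@H]1C | intermediate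
25 | 9β-hydroxy-11-iodo-3α-[(2E,4E,6E)-5-methyldodeca-2,4,6-trienoyloxy]-10βH-12-noreremophil-7(11)Z-en-8-one | CCCCC/C=C/C(C)=C/C=C/C(=O)O[C@@H]1CC[C@@H]2[C@@H](O)C(=O)/C(=C(/C)I)C[C@]2(C)[C@H]1C | intermediate
26 | 9β,12-dihydroxy-3α-[(2E,4E,6E)-5-methyldodeca-2,4,6-trienoyloxy]-10βH-eremophil-7(11)Z-en-8-one (CNP0226738.1) | CCCCC/C=C/C(C)=C/C=C/C(=O)O[C@@H]1CC[C@@H]2[C@@H](O)C(=O)/C(=C(/C)CO)C[C@]2(C)[C@H]1C | target

**Step count**
Total: 18 steps. Longest linear sequence: 14 steps (steps 1–11 and 16–18); fragment 2 takes 4 steps (12–15).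

**Steps most likely to fail**

Step 10 (proposed new method). What may go wrong: the internal alkyl alkyne may be activated too slowly, or ionisation at the tertiary propargylic carbon (transposition or dehydration) may outrun migration of the unstrained ring bond. The fallback uses the precedented haloalkynol variant; it sets out from 13 and comes back at 15. Addition of ethynylmagnesium bromide with CeCl3 to 13 should give the 8-ethynyl carbinol F1. Iodination of the terminal alkyne (NIS, catalytic AgNO3, acetone) gives the iodoalkyne F2. Bromonium-induced ring enlargement (NBS, catalytic PhI(OH)OTs, MeCN) should then give the (E)-bromo(iodo)methylidene decalone F3, with bromine anti to the migrated C6 and therefore cis to the C8 carbonyl. Chemoselective Negishi methylation of the C–I bond (MeZnCl, Pd(PPh3)4, THF, rt) gives the (Z)-vinyl bromide F4. Copper-catalysed bromide-to-iodide exchange with retention (CuI, N,N'-dimethylethylenediamine, NaI, dioxane, 110 °C) returns 15.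

Step 3. What may go wrong: facial selectivity in the enolate allylation may erode or reverse, because the electrophile must enter 1,3-syn to the pseudoaxial C3 silyloxy group, which would give the trans-dimethyl epimer at C5. The fallback puts the quaternary centre under catalyst control; it sets out from 3 and comes back at 5. The cuprate enolate 4 is trapped with Me3SiCl as the trimethylsilyl enol ether F5. Cleavage with MeLi and O-acylation with allyl chloroformate give the allyl enol carbonate F6. Decarboxylative Tsuji allylation with Pd2(dba)3 and (S)-t-BuPHOX, the ligand enantiomer matched to the required configuration, should deliver 5.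

Step 18. What may go wrong: transmetalation of the sp3 stannane at a tetrasubstituted alkenylpalladium centre may be slow in the fully functionalised substrate, allowing protodehalogenation or alkene isomerisation; the product may also cyclodehydrate to the furan on prolonged heating. The fallback moves the hydroxymethylation to the robust stage after the key step; it sets out from 15 and comes back at 26. Stille coupling of 15 with Bu3SnCH2OH at 80 °C gives the allylic alcohol F7. Silylation (TBDPSCl, imidazole) gives the primary TBDPS ether F8. HF·pyridine removes only the C3 TBS ether to give the C3 alcohol F9. Steglich esterification with 23 gives the trienoate F10. Buffered TBAF/AcOH removes both remaining silyl ethers to give 26.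

**Further compounds**
F1 | step 10 | 3α-(tert-butyldimethylsilyloxy)-8α-ethynyl-8β-hydroxy-9β-(triisopropylsilyloxy)-4β,5β-dimethyl-10βH-hydrindane | CC(C)(C)[Si](C)(C)O[C@@H]1CC[C@@H]2[C@@H](O[Si](C(C)C)(C(C)C)C(C)C)[C@](O)(C#C)C[C@]2(C)[C@H]1C
F2 | step 10 | 3α-(tert-butyldimethylsilyloxy)-8β-hydroxy-8α-(iodoethynyl)-9β-(triisopropylsilyloxy)-4β,5β-dimethyl-10βH-hydrindane | CC(C)(C)[Si](C)(C)O[C@@H]1CC[C@@H]2[C@@H](O[Si](C(C)C)(C(C)C)C(C)C)[C@](O)(C#CI)C[C@]2(C)[C@H]1C
F3 | step 10 | 11-bromo-3α-(tert-butyldimethylsilyloxy)-11-iodo-9β-(triisopropylsilyloxy)-10βH-12,13-dinoreremophil-7(11)E-en-8-one | CC(C)(C)[Si](C)(C)O[C@@H]1CC[C@@H]2[C@@H](O[Si](C(C)C)(C(C)C)C(C)C)C(=O)/C(=C(/I)Br)C[C@]2(C)[C@H]1C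
F4 | step 10 | 11-bromo-3α-(tert-butyldimethylsilyloxy)-9β-(triisopropylsilyloxy)-10βH-12-noreremophil-7(11)Z-en-8-one | CC(C)(C)[Si](C)(C)O[C@@H]1CC[C@@H]2[C@@H](O[Si](C(C)C)(C(C)C)C(C)C)C(=O)/C(=C(/C)Br)C[C@]2(C)[C@H]1C
F5 | step 3 | (3R,4R)-4-(tert-butyldimethylsilyloxy)-2,3-dimethyl-1-(trimethylsilyloxy)cyclohex-1-ene | CC(C)(C)[Si](C)(C)O[C@@H]1CCC(O[Si](C)(C)C)=C(C)[C@H]1C
F6 | step 3 | allyl (3R,4R)-4-(tert-butyldimethylsilyloxy)-2,3-dimethylcyclohex-1-en-1-yl carbonate | CC(C)(C)[Si](C)(C)O[C@@H]1CCC(OC(=O)OCC=C)=C(C)[C@H]1C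
F7 | step 18 | 3α-(tert-butyldimethylsilyloxy)-12-hydroxy-9β-(triisopropylsilyloxy)-10βH-eremophil-7(11)Z-en-8-one | CC(C)(C)[Si](C)(C)O[C@@H]1CC[C@@H]2[C@@H](O[Si](C(C)C)(C(C)C)C(C)C)C(=O)/C(=C(/C)CO)C[C@]2(C)[C@H]1C
F8 | step 18 | 3α-(tert-butyldimethylsilyloxy)-12-(tert-butyldiphenylsilyloxy)-9β-(triisopropylsilyloxy)-10βH-eremophil-7(11)Z-en-8-one | CC(C)(C)[Si](C)(C)O[C@@H]1CC[C@@H]2[C@@H](O[Si](C(C)C)(C(C)C)C(C)C)C(=O)/C(=C(/C)CO[Si](c3ccccc3)(c3ccccc3)C(C)(C)C)C[C@]2(C)[C@H]1C
F9 | step 18 | 12-(tert-butyldiphenylsilyloxy)-3α-hydroxy-9β-(triisopropylsilyloxy)-10βH-eremophil-7(11)Z-en-8-one | O[C@@H]1CC[C@@H]2[C@@H](O[Si](C(C)C)(C(C)C)C(C)C)C(=O)/C(=C(/C)CO[Si](c3ccccc3)(c3ccccc3)C(C)(C)C)C[C@]2(C)[C@H]1C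
F10 | step 18 | 12-(tert-butyldiphenylsilyloxy)-3α-[(2E,4E,6E)-5-methyldodeca-2,4,6-trienoyloxy]-9β-(triisopropylsilyloxy)-10βH-eremophil-7(11)Z-en-8-one | CCCCC/C=C/C(C)=C/C=C/C(=O)O[C@@H]1CC[C@@H]2[C@@H](O[Si](C(C)C)(C(C)C)C(C)C)C(=O)/C(=C(/C)CO[Si](c3ccccc3)(c3ccccc3)C(C)(C)C)C[C@]2(C)[C@H]1C
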